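## The problem

The decalin is numbered so that C1 carries the dienoic acid, C2 the but-2-en-2-yl group, C3=C4 the ring A alkene, C4a/C8a the ring fusion, C7 the sulfate and C8 the methyl group. Target 21 is then a cis-fused octalin with six contiguous stereocentres. On ring B the four groups O7, the C8 methyl, the C8a–C1 bond and the C4a–C4 bond all sit on one face; on ring A the C1 chain is trans to the C2 butenyl group. C7 and C8 can be set first in a simple ring B precursor and can then govern C8a, C4a and C1. C2 lies between two sp2 carbons, cannot be reached from ring B, and has to arrive preset. The secondary hydrogen sulfate is labile to acid and heat, the (2E,4E)-dienoic acid is a Michael acceptor prone to isomerisation, and the C2–H bond is doubly allylic. These groups must be made late or spared strong base, acid and hydrogen-abstracting radicals. Ring A must keep a trisubstituted alkene at C3=C4 beside the equally substituted butenyl alkene, so late unselective alkene chemistry is excluded. The enabling feature is that O7 and the carbon attached to C1 are cis-1,3 (diaxial) on ring B and that this carbon is at the aldehyde level. An acetal can tie O7 to it, a radical at C1 is then delivered to C8a of a C4a=C8a alkene, and the C4a radical so formed can close ring A at C4, where a leaving radical restores C3=C4.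

## Retrosynthesis

The sulfate and the free acid are removed first. Target 21 comes from the pyridinium sulfate ester 20 by saponification, and 20 from hydroxy dienoate 19 by O-sulfation. No skeletal bond is cut; the point is to keep the two most fragile groups out of every C–C bond-forming step. The forward steps must leave the dienoate geometry and the sulfate ester intact.

The C=C bond next to C1 is cut next, giving lactol 18 and a four-carbon phosphonate. A cut one alkene further out would need an enal that is exposed to conjugate addition by the free C7 hydroxyl. The lactol instead holds O7 and the aldehyde carbon in one masked unit until the moment of olefination. Lactol 18 is the hydrolysis product of ethyl acetal 17. The olefination must give the 2E,4E diene without epimerising C1.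

In 17 the bonds C1–C8a and C4–C4a are cut together, leading to the acyclic-arm bromoacetal 16. The neighbouring pair C1–C2/C4a–C8a (a Diels–Alder cut) would demand a Z dienophile and a Z diene terminus to reach this relative configuration. The chosen pair lets O7, already cis to the C8 methyl, deliver C1 to its own face and turns two rings and three stereocentres (C1, C4a, C8a) into one operation. The precursor is a monocyclic cyclohexenyl acetal with only three stereocentres of consequence (C2, C7, C8). The forward step must close 6-exo at C8a, then 6-endo at C4 with loss of the sulfur radical.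

The C–S bond of 16 is cut to alkenyl iodide 14 and benzenethiol 15. Sulfur could be carried from the start, but it would then meet the electrophilic bromine of the tethering step and would make the allylic alcohol of the arm prone to ionisation. Iodine is inert in all those steps but would not survive the cathode, so the exchange is placed directly before the key step. The coupling must take place at the C(sp2)–I bond in the presence of the secondary bromide.

Bromoacetal 14 is cut at the acetal C–O bond and the C–Br bond to enol ether 10 and alcohol 13. This is the standard three-component assembly of a bromoacetal and joins two fragments of similar size at a late, convergent point. The bromination must occur only at the enol ether.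

Alcohol 13 is opened at its ring alkene to diene 12 (ring-closing metathesis), and 12 is cut between the carbinol and methyl-bearing carbons to pent-4-enal 11 and an E crotyl unit. This replaces an epoxide-opening, inversion and resolution sequence by two steps that set C7 and C8 absolutely. The crotylation must be anti and face-selective.

Enol ether 10 is traced through acetal 9 to aldehyde 8 and ester 7. The C1–C2 bond of 7 is cut by a Claisen disconnection through ketene acetal 6 to allylic alcohol 5. This cut makes C2 from an easily set carbinol centre and creates the E butenyl group in the same event. Alcohol 5 comes from dienone 4 by catalyst-controlled reduction, 4 from aldehyde 2 and ylide 3, and 2 from the iodo alcohol 1. The rearrangement must pass through one chair only.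

## Roads not taken

Alternative 1: The two ring alkenes are cut (C3=C4 and C5=C6) in tetraene lactone A1. In the forward sense the second-generation Grubbs catalyst would pair the C7 vinyl with one vinyl of the divinylmethyl group on C8a (ring B) and the isopropenyl group on C2 with the other (ring A), fixing C4a and giving tricyclic lactone A2.
- Merits: metathesis is a thoroughly established ring closure, no radical is involved, and the lactone plays the role of the acetal tether, with O7 and the C1 carbon masked together. In certainty of the key step this road is better than the chosen plan.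
- Weak points: A2 keeps a C5=C6 alkene that must be hydrogenated beside C3=C4 and the butenyl alkene. Five stereocentres (C1, C2, C7, C8, C8a) must be built acyclically before the key step. The butenyl alkene can compete with the isopropenyl group in the ring A closure.
- Comparison: the chosen plan forms three of the six centres in the key step from two fragments that carry one and two centres, and needs no chemoselective hydrogenation.

Alternative 2: The C4a–C5 bond is cut by a retro-[3,3] step to the bridged vinyl carbinol A3, a bicyclo[2.2.2]octenol. Forward, the potassium alkoxide (KH, 18-crown-6) would undergo an anionic oxy-Cope shift that forms C4a–C5, breaks C3–C7 and gives the cis-fused C7 ketone A4 after protonation.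
- Merits: this is a textbook entry to cis-decalins; the C3=C4 alkene and an oxygen at C7 arrive in the right places, and the ring fusion is secured by the cage. The key step is again safer than the cascade.
- Weak points: A3 holds six stereocentres including a quaternary bridgehead, and needs a face- and regioselective cycloaddition and a face-selective vinyl addition to build. The doubly allylic C2–H is exposed to KH. Afterwards C7 must be reduced to the axial alcohol next to an epimerisable C8, and the C1 silyloxymethyl group must be raised to the aldehyde.
- Comparison: the stereochemical burden moves into the cage and the step count rises. The chosen plan sets O7 and the C8 methyl by one crotylation and then uses O7 as the controlling element.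

Alternative 3: Ring B is cut at C8–C8a and C4a–C5 to the Z silyloxydiene A5 and the quinone monoketal A6. Forward, a cationic oxazaborolidine catalyst (from α,α-diphenylprolinol and o-tolylboronic acid, activated by HN(SO2CF3)2) would give the cis-fused adduct A7.
- Merits: it is catalytic, enantioselective, convergent from achiral materials, and sets the ring fusion and C8 in one step. In absolute stereocontrol by a catalyst and in reliability it is superior.
- Weak points: ring A arrives as a ketal enone. The butenyl group still has to be added at C2, the C4 carbonyl removed with the alkene placed at C3=C4, and C1 homologated by one carbon with control. C8, C4a and C8a are each next to a carbonyl and can epimerise, and the C7 enol ether must become the axial alcohol.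
- Comparison: the sequence after the key step is long. The chosen plan needs four functional-group steps after its key step, because the tether carbon is already the aldehyde carbon and ring A is formed with its final substitution.

Key step: step 11

Assumptions:
- Compounds 1 and 3 are taken as commercial.
- The crotylborane from (−)-Ipc2BOMe is taken to attack the Si face of pent-4-enal, as with simple aliphatic aldehydes. If the opposite sense were found, the antipodal borane would be used.
- Decalin numbering as defined in the first section is used for 17–21.

## Steps

Step 1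
Reactants: 1 (E)-3-iodo-2-methylprop-2-en-1-ol
Product: 2 (E)-3-iodo-2-methylprop-2-enal
Conditions: MnO2, CH2Cl2, rt
Reagents that add atoms: none
Why: Allylic oxidation on MnO2 is neutral, stops at the enal and leaves the alkenyl iodide and its E geometry untouched; the volatile aldehyde is carried on as a solution.

Step 2
Reactants: 2 (E)-3-iodo-2-methylprop-2-enal; 3 3-(triphenyl-λ5-phosphanylidene)butan-2-one
Product: 4 (3E,5E)-6-iodo-3,5-dimethylhexa-3,5-dien-2-one
Conditions: toluene, 90 °C
Reagents that add atoms: none
Why: Wittig olefination with a ketone-stabilised, α-branched ylide gives the E trisubstituted enone; no base is present that could affect the iodide.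

Step 3
Reactants: 4 (3E,5E)-6-iodo-3,5-dimethylhexa-3,5-dien-2-one
Product: 5 (2R,3E,5E)-6-iodo-3,5-dimethylhexa-3,5-dien-2-ol
Conditions: (S)-2-methyl-CBS-oxazaborolidine (C18H20BNO, 20 mol%), catecholborane, toluene, −78 °C; then MeOH
Reagents that add atoms: none
Why: Corey–Bakshi–Shibata reduction: the alkenyl group acts as the large substituent, so the (S)-catalyst should deliver hydride to give the (R)-carbinol; catecholborane at low temperature reduces the carbonyl 1,2 without hydroborating the diene.

Step 4
Reactants: 5 (2R,3E,5E)-6-iodo-3,5-dimethylhexa-3,5-dien-2-ol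
Product: 7 ethyl (3R,4E)-3-[(1E)-1-iodoprop-1-en-2-yl]-4-methylhex-4-enoate, via mixed ketene acetal 6 (not isolated)
Conditions: CH3C(OEt)3, EtCO2H (cat.), 135 °C, EtOH distilled off
Reagents that add atoms: triethyl orthoacetate, CCOC(C)(OCC)OCC
Why: Johnson–Claisen rearrangement through the chair with the carbinol methyl equatorial transfers the C–O chirality to the new C–C bond (the future C2, R) and creates the (E)-but-2-en-2-yl group. The ethoxy group of the ketene acetal penalises the axial-methyl chair, which would give the Z alkene and the opposite C2.

Step 5
Reactants: 7 ethyl (3R,4E)-3-[(1E)-1-iodoprop-1-en-2-yl]-4-methylhex-4-enoate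
Product: 8 (3R,4E)-3-[(1E)-1-iodoprop-1-en-2-yl]-4-methylhex-4-enal
Conditions: i-Bu2AlH (1.1 equiv), CH2Cl2, −78 °C; then aq. potassium sodium tartrate
Reagents that add atoms: none
Why: Partial ester reduction stops at the aluminium hemiacetal at −78 °C and releases the aldehyde on work-up; the stereocentre is β to the carbonyl and cannot epimerise by enolisation.

Step 6
Reactants: 8 (3R,4E)-3-[(1E)-1-iodoprop-1-en-2-yl]-4-methylhex-4-enal
Product: 10 (1E,3R,4E)-3-(2-ethoxyethenyl)-1-iodo-2,4-dimethylhexa-1,4-diene (enol ether E/Z mixture), via diethyl acetal 9 (not isolated)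
Conditions: HC(OEt)3, pyridinium p-toluenesulfonate (cat.), EtOH, rt; evaporate; then Me3SiOTf, i-Pr2NEt, CH2Cl2, −20 °C to rt
Reagents that add atoms: triethyl orthoformate, CCOC(OCC)OCC
Why: Acetalisation followed by silyl triflate-induced loss of ethanol (ionisation to the oxocarbenium ion, deprotonation at the only α-CH2) gives the enol ether; its E/Z ratio is irrelevant because both isomers lead to the same bromoacetals.

Step 7
Reactants: 11 pent-4-enal
Product: 12 (3S,4R)-3-methylocta-1,7-dien-4-ol
Conditions: (E)-but-2-ene, KOt-Bu, n-BuLi, THF, −78 to −45 °C; (−)-Ipc2BOMe; BF3·OEt2; then 11, −78 °C; NaOH, H2O2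
Reagents that add atoms: (E)-crotyldiisopinocampheylborane made in the flask from (E)-but-2-ene, C/C=C/CB([C@@H]1C[C@@H]2C[C@H]([C@H]1C)C2(C)C)[C@@H]1C[C@@H]2C[C@H]([C@H]1C)C2(C)C
Why: Brown crotylboration through a closed Zimmerman–Traxler chair: the E crotyl geometry gives the anti relationship and the isopinocampheyl groups select the aldehyde face, setting the future C7 (R) and C8 (S).

Step 8
Reactants: 12 (3S,4R)-3-methylocta-1,7-dien-4-ol
Product: 13 (1R,2S)-2-methylcyclohex-3-en-1-ol
Conditions: second-generation Grubbs catalyst (2 mol%), CH2Cl2, 40 °C
Reagents that add atoms: none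
Why: Ring-closing metathesis of a 1,7-diene to a cyclohexene is fast and driven by loss of ethene; the anti open-chain relationship becomes cis on the ring and the free hydroxyl is tolerated.

Step 9
Reactants: 10 (1E,3R,4E)-3-(2-ethoxyethenyl)-1-iodo-2,4-dimethylhexa-1,4-diene; 13 (1R,2S)-2-methylcyclohex-3-en-1-ol
Product: 14 (1R,2S)-1-{[(3R,4E)-2-bromo-1-ethoxy-3-[(1E)-1-iodoprop-1-en-2-yl]-4-methylhex-4-en-1-yl]oxy}-2-methylcyclohex-3-ene (mixture at the acetal and bromide carbons)
Conditions: N-bromosuccinimide, CH2Cl2, −78 to −40 °C
Reagents that add atoms: N-bromosuccinimide, O=C1CCC(=O)N1Br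
Why: Bromoetherification of an enol ether, the tether-forming half of the Ueno–Stork protocol: the enol ether is by far the most nucleophilic alkene, and the bromo-oxocarbenium ion is trapped by alcohol 13. The alkenyl iodide, the trisubstituted alkene and the ring alkene should not react at −78 °C.

Step 10
Reactants: 14 iodo bromoacetal (as above); 15 benzenethiol
Product: 16 (1R,2S)-1-{[(3R,4E)-2-bromo-1-ethoxy-4-methyl-3-[(1E)-1-(phenylsulfanyl)prop-1-en-2-yl]hex-4-en-1-yl]oxy}-2-methylcyclohex-3-ene (mixture at the acetal and bromide carbons)
Conditions: Pd2(dba)3 (2.5 mol%), Xantphos (5 mol%), i-Pr2NEt, 1,4-dioxane, 50 °C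
Reagents that add atoms: none
Why: Palladium-catalysed cross-coupling of an alkenyl iodide with a thiol proceeds with retention of the E geometry. Zerovalent palladium inserts into the C(sp2)–I bond far faster than into the hindered secondary C–Br bond, and the weak amine base and the branched neighbours disfavour substitution or elimination at the bromide.

Step 11
Reactants: 16 phenylsulfanyl bromoacetal (as above)
Product: 17 tricyclic lactol ethyl ether: the cis-fused octalin of the target with O7 and C1 bridged by CH(OEt), C2 butenyl, C3=C4 and C8 methyl in place; C1, C2, C4a, C7, C8, C8a configured as in 21; acetal carbon a mixture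
Conditions: Ni(cyclam)(ClO4)2 (10 mol%), n-Bu4NBF4, DMF, carbon-fibre cathode, Mg anode, undivided cell, constant current (2.2 F/mol), rt
Reagents that add atoms: none
Why: Proposed new method: monovalent nickel, formed at the cathode from the divalent nickel cyclam salt, cleaves the C–Br bond by electron transfer, and the C1 radical closes the tetrahydropyran by 6-exo-trig attack on C8a through a chair in which O7 is pseudo-axial on the ring B half-chair. The secondary C4a radical then closes ring A by 6-endo-trig attack on the sulfur-bearing C4, and the tertiary C3 radical expels PhS•, which is reduced to thiolate, so the alkene C3=C4 is formed without any hydrogen donor. The closest known reaction types are nickel- and cobalt-mediated electroreductive Ueno–Stork bromoacetal cyclisations and radical addition–fragmentation at vinyl sulfides; their union in one cascade with a 6-endo ipso closure is not established. C8a is set by the tether, which reaches the alkene only from the O7 face. C1 is set in the pyran chair, where the C2 arm takes the equatorial site away from the C8 methyl; the C1 epimer cannot reach C4a. C4a is set because the axial C8a–C1 bond holds the acceptor on the same face, so only the cis fusion is accessible. The step needs 6-endo over 5-exo closure, which the fully substituted C3 and the larger LUMO coefficient at the sulfur-bearing carbon should secure. It also needs closure onto the sulfide arm and not the butenyl arm, which the C2 configuration favours: with the sulfide arm in the ring the butenyl group sits pseudo-axial, anti to the acetal carbon and free of allylic 1,2-strain, whereas the other pairing forces the spectator arm pseudo-equatorial against a vinylic methyl. Dry DMF keeps the expelled sulfur as thiolate, not as the hydrogen-donating thiol, and the low steady radical concentration of mediated electrolysis lets the slow bridged 6-exo closure compete with reduction.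

Step 12
Reactants: 17 tricyclic lactol ethyl ether
Product: 18 tricyclic lactol (cyclic hemiacetal of the C1 formyl group with the C7 hydroxyl; anomer mixture)
Conditions: 1 M HCl, THF, rt
Reagents that add atoms: water, O
Why: Acid hydrolysis of the mixed acetal through the ring oxocarbenium ion (not at a bridgehead) gives the lactol; the isolated trisubstituted alkenes are inert to dilute acid at room temperature.

Step 13
Reactants: 18 tricyclic lactol
Product: 19 ethyl (2E,4E)-5-[(1R,2R,4aS,7R,8S,8aR)-2-[(2E)-but-2-en-2-yl]-7-hydroxy-3,8-dimethyl-1,2,4a,5,6,7,8,8a-octahydronaphthalen-1-yl]penta-2,4-dienoate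
Conditions: (EtO)2P(O)CH2CH=CHCO2Et, LiN(SiMe3)2, THF, −78 to 0 °C
Reagents that add atoms: triethyl 4-phosphonocrotonate, CCOC(=O)/C=C/CP(=O)(OCC)OCC
Why: Horner–Wadsworth–Emmons olefination of the open hydroxy aldehyde in equilibrium with the lactol gives the 2E,4E dienoate and frees the C7 hydroxyl; the weakly basic stabilised anion and low temperature should limit epimerisation at C1.

Step 14
Reactants: 19 hydroxy dienoate
Product: 20 pyridinium salt of the C7 sulfate monoester of 19
Conditions: SO3·pyridine, pyridine, 40 °C
Reagents that add atoms: sulfur trioxide–pyridine complex, [O-]S(=O)(=O)[n+]1ccccc1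
Why: O-Sulfation of a secondary alcohol with the SO3–pyridine complex; ester and alkenes are inert and the product is kept as its salt.

Step 15
Reactants: 20 pyridinium sulfate ester
Product: 21 (2E,4E)-5-[(1R,2R,4aS,7R,8S,8aR)-2-[(2E)-but-2-en-2-yl]-3,8-dimethyl-7-(sulfooxy)-1,2,4a,5,6,7,8,8a-octahydronaphthalen-1-yl]penta-2,4-dienoic acid
Conditions: LiOH, THF/H2O, rt; then 1 M HCl to pH 2, 0 °C; C18 desalting
Reagents that add atoms: lithium hydroxide, [Li+].[OH-]
Why: Saponification of the ethyl ester; alkyl sulfate monoanions resist hydroxide at room temperature, so only the ester is cleaved, and brief cold acidification should give the free acid form.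

## Compound list

1 | (E)-3-iodo-2-methylprop-2-en-1-ol | OC/C(C)=C/I | starting material
2 | (E)-3-iodo-2-methylprop-2-enal | O=C/C(C)=C/I | intermediate
3 | 3-(triphenyl-λ5-phosphanylidene)butan-2-one | CC(=O)C(C)=P(c1ccccc1)(c1ccccc1)c1ccccc1 | starting material
4 | (3E,5E)-6-iodo-3,5-dimethylhexa-3,5-dien-2-one | CC(=O)/C(C)=C/C(C)=C/I | intermediate
5 | (2R,3E,5E)-6-iodo-3,5-dimethylhexa-3,5-dien-2-ol | C[C@@H](O)/C(C)=C/C(C)=C/I | intermediate
6 | mixed ketene acetal, 1-ethoxyvinyl ether of 5 | C[C@@H](OC(=C)OCC)/C(C)=C/C(C)=C/I | intermediate (not isolated)
7 | ethyl (3R,4E)-3-[(1E)-1-iodoprop-1-en-2-yl]-4-methylhex-4-enoate | C/C=C(\C)[C@H](/C(C)=C/I)CC(=O)OCC | intermediate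
8 | (3R,4E)-3-[(1E)-1-iodoprop-1-en-2-yl]-4-methylhex-4-enal | C/C=C(\C)[C@H](/C(C)=C/I)CC=O | intermediate
9 | (1E,3R,4E)-3-(2,2-diethoxyethyl)-1-iodo-2,4-dimethylhexa-1,4-diene | C/C=C(\C)[C@H](/C(C)=C/I)CC(OCC)OCC | intermediate (not isolated)
10 | (1E,3R,4E)-3-(2-ethoxyethenyl)-1-iodo-2,4-dimethylhexa-1,4-diene (enol ether E/Z mixture) | C/C=C(\C)[C@H](/C(C)=C/I)C=COCC | intermediate
11 | pent-4-enal | C=CCCC=O | starting material
12 | (3S,4R)-3-methylocta-1,7-dien-4-ol | C=CCC[C@@H](O)[C@@H](C)C=C | intermediate
13 | (1R,2S)-2-methylcyclohex-3-en-1-ol | O[C@@H]1CCC=C[C@@H]1C | intermediate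
14 | (1R,2S)-1-{[(3R,4E)-2-bromo-1-ethoxy-3-[(1E)-1-iodoprop-1-en-2-yl]-4-methylhex-4-en-1-yl]oxy}-2-methylcyclohex-3-ene (mixture at acetal and bromide carbons) | C/C=C(\C)[C@H](/C(C)=C/I)C(Br)C(OCC)O[C@@H]1CCC=C[C@@H]1C | intermediate
15 | benzenethiol | Sc1ccccc1 | starting material
16 | (1R,2S)-1-{[(3R,4E)-2-bromo-1-ethoxy-4-methyl-3-[(1E)-1-(phenylsulfanyl)prop-1-en-2-yl]hex-4-en-1-yl]oxy}-2-methylcyclohex-3-ene (mixture at acetal and bromide carbons) | C/C=C(\C)[C@H](/C(C)=C/Sc1ccccc1)C(Br)C(OCC)O[C@@H]1CCC=C[C@@H]1C | intermediate
17 | tricyclic lactol ethyl ether (cis-octalin of 21 with O7–CH(OEt)–C1 bridge; acetal carbon a mixture) | C/C=C(\C)[C@@H]1C(C)=C[C@H]2CC[C@@H]3[C@@H](C)[C@H]2[C@H]1C(OCC)O3 | intermediate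
18 | tricyclic lactol (O7–CH(OH)–C1 bridge; anomer mixture) | C/C=C(\C)[C@@H]1C(C)=C[C@H]2CC[C@@H]3[C@@H](C)[C@H]2[C@H]1C(O)O3 | intermediate
19 | ethyl (2E,4E)-5-[(1R,2R,4aS,7R,8S,8aR)-2-[(2E)-but-2-en-2-yl]-7-hydroxy-3,8-dimethyl-1,2,4a,5,6,7,8,8a-octahydronaphthalen-1-yl]penta-2,4-dienoate | C/C=C(\C)[C@@H]1C(C)=C[C@H]2CC[C@@H](O)[C@@H](C)[C@H]2[C@H]1/C=C/C=C/C(=O)OCC | intermediate
20 | pyridinium salt of the C7 sulfate monoester of 19 | C/C=C(\C)[C@@H]1C(C)=C[C@H]2CC[C@@H](OS(=O)(=O)[O-])[C@@H](C)[C@H]2[C@H]1/C=C/C=C/C(=O)OCC.c1cc[nH+]cc1 | intermediate
21 | (2E,4E)-5-[(1R,2R,4aS,7R,8S,8aR)-2-[(2E)-but-2-en-2-yl]-3,8-dimethyl-7-(sulfooxy)-1,2,4a,5,6,7,8,8a-octahydronaphthalen-1-yl]penta-2,4-dienoic acid | C/C=C(\C)[C@@H]1C(C)=C[C@H]2CC[C@@H](OS(=O)(=O)O)[C@@H](C)[C@H]2[C@H]1/C=C/C=C/C(=O)O | target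

## Step count and risk

Total: 15 steps. Longest linear sequence: 13 steps (steps 1–6 and 9–15).

**Step 11 (key step).**
- What may go wrong: the C1 radical may be lost before the slow bridged 6-exo closure, by 1,5-hydrogen transfer from the acetal C–H bonds or by further reduction with loss of alkoxide. The C4a radical may close 5-exo at C3 to the sulfur-stabilised radical, close onto the butenyl arm, or be captured by nickel or by thiolate-derived species. The acetal epimer whose ethoxy group must point over ring B may close sluggishly.
- Fallback (known reaction types): the route is left at iodide 14, before sulfur is introduced. A cobaloxime-catalysed radical cyclisation (Co(dmgH)2(py)Cl, NaBH4, EtOH, visible light) should give the bicyclic alkenyl acetal F1. Monovalent cobalt attacks the C–Br bond, the C1 radical closes 6-exo, and the C4a radical is captured by cobalt and loses hydridocobaloxime towards C5, the bridgehead side being barred. A tin hydride vinyl radical cyclisation (Bu3SnH, 2,2′-azobis(isobutyronitrile), benzene, 80 °C, slow addition) then closes ring A 6-exo from C4 onto C4a and reduces the C5 radical. The sequence returns to the route at 17.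

**Step 10.**
- What may go wrong: displacement of the secondary bromide by thiolate, base-induced loss of HBr towards the doubly allylic C–H, or deactivation of palladium by thiolate.
- Fallback: the order is changed. Enol ether 10 is coupled with thiol 15 under the same palladium catalysis, where no alkyl bromide is present, to give the phenylsulfanyl enol ether F2. F2 is then joined to alcohol 13 with N-bromosuccinimide at −78 °C, relying on the much higher nucleophilicity of the enol ether over the vinyl sulfide. The sequence returns at 16.

**Step 9.**
- What may go wrong: incomplete capture of the bromo-oxocarbenium ion by the hindered, volatile secondary alcohol, with succinimide incorporation or dibromination, so that the ring fragment is wasted.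
- Fallback: the tether is formed by acetal exchange. Enol ether 10 is brominated in ethanol (N-bromosuccinimide, EtOH, −40 °C) to the α-bromo diethyl acetal F3. One ethoxy group is then exchanged for alcohol 13 (pyridinium p-toluenesulfonate, benzene, removal of ethanol). The sequence returns at 14.

**Step 13.**
- What may go wrong: base-mediated epimerisation at C1 of the open hydroxy aldehyde, re-addition of the C7 alkoxide to the dienoate (closing the pyran again), or partial formation of the 4Z isomer.
- Fallback: the chain is built in two neutral Wittig steps. Lactol 18 with Ph3P=CHCHO (toluene, 80 °C) should give the hydroxy enal F4, and F4 with Ph3P=CHCO2Et (CH2Cl2, rt) returns to 19. No alkoxide or strong base is present.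

**Step 15.**
- What may go wrong: loss of the sulfate, or acid-promoted reactions of the skipped diene, during acidification of the sulfate ester salt.
- Fallback: the order of the last two steps is reversed. Ester 19 is saponified (LiOH, THF/H2O) to the hydroxy acid F5. F5 is sulfated with SO3·pyridine (the mixed acyl sulfate is hydrolysed in the aqueous bicarbonate work-up) and passed through an acidic ion-exchange resin at 0 °C. The sequence returns at 21.

## Further compounds

F1 | step 11 | 3-ethoxy-9-methyl-2-oxabicyclo[3.3.1]non-6-ene carrying at C4 the (1E,3R,4E)-1-iodo-2,4-dimethylhexa-1,4-dien-3-yl arm (decalin C4a=C5 alkene; acetal carbon a mixture) | C/C=C(\C)[C@H](/C(C)=C/I)[C@@H]1C(OCC)O[C@@H]2CC=C[C@H]1[C@@H]2C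
F2 | step 10 | {[(1E,3R,4E)-3-(2-ethoxyethenyl)-2,4-dimethylhexa-1,4-dien-1-yl]sulfanyl}benzene (enol ether E/Z mixture) | C/C=C(\C)[C@H](/C(C)=C/Sc1ccccc1)C=COCC
F3 | step 9 | (1E,3R,4E)-3-(1-bromo-2,2-diethoxyethyl)-1-iodo-2,4-dimethylhexa-1,4-diene (bromide carbon a mixture) | C/C=C(\C)[C@H](/C(C)=C/I)C(Br)C(OCC)OCC
F4 | step 13 | (2E)-3-[(1R,2R,4aS,7R,8S,8aR)-2-[(2E)-but-2-en-2-yl]-7-hydroxy-3,8-dimethyl-1,2,4a,5,6,7,8,8a-octahydronaphthalen-1-yl]prop-2-enal | C/C=C(\C)[C@@H]1C(C)=C[C@H]2CC[C@@H](O)[C@@H](C)[C@H]2[C@H]1/C=C/C=O
F5 | step 15 | (2E,4E)-5-[(1R,2R,4aS,7R,8S,8aR)-2-[(2E)-but-2-en-2-yl]-7-hydroxy-3,8-dimethyl-1,2,4a,5,6,7,8,8a-octahydronaphthalen-1-yl]penta-2,4-dienoic acid | C/C=C(\C)[C@@H]1C(C)=C[C@H]2CC[C@@H](O)[C@@H](C)[C@H]2[C@H]1/C=C/C=C/C(=O)O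
A1 | alternative 1 | tetraene δ-lactone with C7 vinyl, C8 methyl, C8a divinylmethyl and a C1 CH(butenyl)(isopropenyl) group | C/C=C(\C)[C@H](C(C)=C)[C@@H]1C(=O)O[C@H](C=C)[C@@H](C)[C@@H]1C(C=C)C=C
A2 | alternative 1 | tricyclic lactone with cis-decalin, C3=C4 and C5=C6 alkenes | C/C=C(\C)[C@@H]1C(C)=C[C@H]2C=C[C@@H]3[C@@H](C)[C@H]2[C@H]1C(=O)O3
A3 | alternative 2 | bridged 2-vinylbicyclo[2.2.2]oct-5-en-2-ol with bridgehead methyl, butenyl, silyloxymethyl and C8 methyl groups | C/C=C(\C)[C@H]1[C@H](CO[Si](C)(C)C(C)(C)C)[C@H]2C=C[C@]1(C)[C@](O)(C=C)[C@H]2C
A4 | alternative 2 | cis-fused C7 ketone with C3=C4 alkene, C2 butenyl, C8 methyl and C1 silyloxymethyl | C/C=C(\C)[C@@H]1C(C)=C[C@H]2CCC(=O)[C@@H](C)[C@H]2[C@H]1CO[Si](C)(C)C(C)(C)C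
A5 | alternative 3 | (Z)-3-(triisopropylsilyloxy)penta-1,3-diene | C/C=C(/C=C)O[Si](C(C)C)(C(C)C)C(C)C
A6 | alternative 3 | 4,4-dimethoxy-2-methylcyclohexa-2,5-dien-1-one | COC1(OC)C=C(C)C(=O)C=C1
A7 | alternative 3 | cis-fused Diels–Alder adduct with C1 ketal, C2=C3 enone on the C4 ketone, C7 silyl enol ether and C8 methyl | COC1(OC)C=C(C)C(=O)[C@H]2CC=C(O[Si](C(C)C)(C(C)C)C(C)C)[C@@H](C)[C@H]21
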